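**Retrosynthetic overview**
- The target is unveiled by acetal hydrolysis; the cyclopentene (the only ring) is closed last, across C1=C2, by an enamine aldol condensation of a 3-substituted 7-acetoxy-6-oxoheptanal.
- The acetoxymethyl ketone comes from a terminal alkyne (gold oxidation with O–H insertion of AcOH); the ring aldehyde comes from a methyl ester.
- Key disconnection, ring C3–side-chain Cα: the carbene-generated homoenolate of (E)-hept-2-en-6-ynal adds to a homogeranyl nitroalkene (masked α-cation of the side-chain aldehyde), giving an anti δ-nitro ester with both stereocentres.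
- The nitroalkene comes from geranyl bromide, acetaldehyde dimethylhydrazone and nitromethane; the enal comes from pent-4-yn-1-ol and the formyl Wittig ylide.

Assumption: the absolute sense of induction in step 4 is assigned by analogy with aryl-substituted substrates; if the first run gives the mirror-image series, the antipodal triazolium salt is used.

**Step 1**
Reactants: 1 geranyl bromide; 2 acetaldehyde N,N-dimethylhydrazone
Product: 5 (4E)-5,9-dimethyldeca-4,8-dienal, via lithiated hydrazone 3 (not isolated), via alkylated hydrazone 4 (not isolated)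
Conditions: LiN(i-Pr)2 (1.05 equiv), THF, 0 °C; then 1, −78 → 0 °C; then sat. aq. oxalic acid/Et2O, rt
Reagents that add atoms: water, O
Why: Aza-enolate (Corey–Enders type) alkylation: the lithiated hydrazone displaces the primary allylic bromide without allylic transposition, and mild biphasic hydrolysis frees the aldehyde without touching the (E)-alkene; no stereocentre is formed.

**Step 2**
Reactants: 5 (4E)-5,9-dimethyldeca-4,8-dienal; 6 nitromethane
Product: 9 (1E,5E)-6,10-dimethyl-1-nitroundeca-1,5,9-triene, via nitro alcohol 7 (not isolated), via nitro mesylate 8 (not isolated)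
Conditions: MeNO2 (10 equiv), tetramethylguanidine (10 mol %), THF, 0 °C; evaporate; MsCl, Et3N, CH2Cl2, −20 → 0 °C
Reagents that add atoms: none
Why: Henry (nitroaldol) addition followed by mesylation and E1cB elimination gives the thermodynamically preferred (E)-nitroalkene; no stereocentre is formed.

**Step 3**
Reactants: 10 pent-4-yn-1-ol; 11 (triphenylphosphoranylidene)acetaldehyde
Product: 13 (2E)-hept-2-en-6-ynal, via pent-4-ynal 12 (not isolated)
Conditions: Dess–Martin periodinane (1.1 equiv), CH2Cl2, 0 °C → rt; then 11 (1.0 equiv), PhMe, 70 °C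
Reagents that add atoms: none
Why: Dess–Martin oxidation to the volatile ynal and in-situ Wittig olefination with the stabilised formyl ylide give the (E)-enal; limiting the ylide to one equivalent suppresses double homologation.

**Step 4 (key step)**
Reactants: 13 (2E)-hept-2-en-6-ynal; 9 (1E,5E)-6,10-dimethyl-1-nitroundeca-1,5,9-triene
Product: 14 methyl (3R,4R,7E)-3-(but-3-yn-1-yl)-8,12-dimethyl-4-(nitromethyl)trideca-7,11-dienoate
Conditions: (5aS,10bR)-N-mesityl aminoindanol-derived triazolium chloride (10 mol %), NaOAc (0.5 equiv), MeOH, rt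
Reagents that add atoms: methanol, CO
Why: N-heterocyclic-carbene-catalysed homoenolate Michael addition with redox esterification: the carbene turns the enal into a Breslow intermediate whose β-carbon, normally an acceptor, attacks the acceptor β-carbon of the nitroalkene. Tautomerisation to the acyl azolium and methanolysis release the catalyst, and the chiral triazolylidene sets both stereocentres (3R,4R, anti) through an open transition state.

**Step 5**
Reactants: 14 methyl (3R,4R,7E)-3-(but-3-yn-1-yl)-8,12-dimethyl-4-(nitromethyl)trideca-7,11-dienoate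
Product: 16 methyl (3R,4R,7E)-3-(but-3-yn-1-yl)-4-(dimethoxymethyl)-8,12-dimethyltrideca-7,11-dienoate, via sodium nitronate 15 (not isolated)
Conditions: NaOMe (1.5 equiv), MeOH, 0 °C; then added to H2SO4/MeOH, −40 → −10 °C; NaHCO3 quench
Reagents that add atoms: methanol, CO
Why: Nef reaction in methanol (acetal variant): only the CH2NO2 carbon is deprotonated, so neither stereocentre can epimerise, and cold acid solvolysis of the nitronate gives the dimethyl acetal directly, masking the side-chain aldehyde for steps 6 to 8.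

**Step 6**
Reactants: 16 methyl (3R,4R,7E)-3-(but-3-yn-1-yl)-4-(dimethoxymethyl)-8,12-dimethyltrideca-7,11-dienoate
Product: 17 (3R,4R,7E)-3-(but-3-yn-1-yl)-4-(dimethoxymethyl)-8,12-dimethyltrideca-7,11-dienal
Conditions: i-Bu2AlH (1.1 equiv), CH2Cl2, −78 °C; MeOH, then aq. KNaC4H4O6
Reagents that add atoms: none
Why: Partial ester reduction: at −78 °C the tetrahedral aluminium hemiacetal persists and collapses to the aldehyde only on work-up; acetal, terminal alkyne and alkenes are inert.

**Step 7**
Reactants: 17 (3R,4R,7E)-3-(but-3-yn-1-yl)-4-(dimethoxymethyl)-8,12-dimethyltrideca-7,11-dienal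
Product: 18 (5R,6R,9E)-6-(dimethoxymethyl)-10,14-dimethyl-2-oxo-5-(2-oxoethyl)pentadeca-9,13-dien-1-yl acetate
Conditions: (Mor-DalPhos)AuNTf2 (5 mol %; Mor-DalPhos = (1-Ad)2P(C6H4-2-morpholino); monovalent gold), 8-methylquinoline N-oxide (1.5 equiv), AcOH (5 equiv), PhCl, rt
Reagents that add atoms: acetic acid, CC(=O)O; 8-methylquinoline N-oxide, Cc1cccc2ccc[n+]([O-])c12
Why: Gold-catalysed oxidation of a terminal alkyne: Markovnikov attack of the N-oxide oxygen and N–O cleavage give an α-oxo gold carbene at the terminal carbon, which inserts into the O–H bond of acetic acid to give the acetoxymethyl ketone; the remote alkenes, aldehyde and acetal do not interfere.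

**Step 8**
Reactants: 18 (5R,6R,9E)-6-(dimethoxymethyl)-10,14-dimethyl-2-oxo-5-(2-oxoethyl)pentadeca-9,13-dien-1-yl acetate
Product: 19 {(3S)-3-[(2R,5E)-1,1-dimethoxy-6,10-dimethylundeca-5,9-dien-2-yl]-2-formylcyclopent-1-en-1-yl}methyl acetate
Conditions: Bn2NH·CF3CO2H (0.3 equiv), PhMe, 50 °C
Reagents that add atoms: none
Why: Intramolecular aldol condensation under enamine catalysis: the enamine of the unbranched aldehyde adds to the activated acetoxy ketone in a five-membered ring closure and dehydrates to the conjugated tetrasubstituted enal, as in the classic amine-salt cyclisation of 3-substituted 6-oxoheptanals. The ring stereocentre is not enolisable and the acetal keeps the side-chain centre fixed.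

**Step 9**
Reactants: 19 {(3S)-3-[(2R,5E)-1,1-dimethoxy-6,10-dimethylundeca-5,9-dien-2-yl]-2-formylcyclopent-1-en-1-yl}methyl acetate
Product: 20 {(3S)-2-formyl-3-[(2R,5E)-6,10-dimethyl-1-oxoundeca-5,9-dien-2-yl]cyclopent-1-en-1-yl}methyl acetate
Conditions: pyridinium p-toluenesulfonate (0.2 equiv), acetone/H2O 10:1, 40 °C
Reagents that add atoms: water, O
Why: Mild acid-catalysed acetal hydrolysis (transacetalisation) unveils the α-branched aldehyde under conditions too weak to epimerise it, cleave the allylic acetate or protonate the trisubstituted alkenes.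

**Compound list**
1 | geranyl bromide, (2E)-1-bromo-3,7-dimethylocta-2,6-diene | BrC/C=C(\C)CCC=C(C)C | starting material
2 | acetaldehyde N,N-dimethylhydrazone | CC=NN(C)C | starting material
3 | lithiated hydrazone (lithium aza-enolate of 2) | C=C[N-]N(C)C.[Li+] | intermediate
4 | alkylated hydrazone, (4E)-5,9-dimethyldeca-4,8-dienal N,N-dimethylhydrazone | CN(C)N=CCC/C=C(\C)CCC=C(C)C | intermediate
5 | (4E)-5,9-dimethyldeca-4,8-dienal | O=CCC/C=C(\C)CCC=C(C)C | intermediate
6 | nitromethane | C[N+](=O)[O-] | starting material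
7 | nitro alcohol, (5E)-6,10-dimethyl-1-nitroundeca-5,9-dien-2-ol (racemic) | [O-][N+](=O)CC(O)CC/C=C(\C)CCC=C(C)C | intermediate
8 | nitro mesylate, (5E)-6,10-dimethyl-1-nitroundeca-5,9-dien-2-yl methanesulfonate (racemic) | [O-][N+](=O)CC(OS(C)(=O)=O)CC/C=C(\C)CCC=C(C)C | intermediate
9 | (1E,5E)-6,10-dimethyl-1-nitroundeca-1,5,9-triene | [O-][N+](=O)/C=C/CC/C=C(\C)CCC=C(C)C | intermediate
10 | pent-4-yn-1-ol | OCCCC#C | starting material
11 | (triphenylphosphoranylidene)acetaldehyde | O=CC=P(c1ccccc1)(c1ccccc1)c1ccccc1 | starting material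
12 | pent-4-ynal | O=CCCC#C | intermediate
13 | (2E)-hept-2-en-6-ynal | O=C/C=C/CCC#C | intermediate
14 | methyl (3R,4R,7E)-3-(but-3-yn-1-yl)-8,12-dimethyl-4-(nitromethyl)trideca-7,11-dienoate | COC(=O)C[C@H]([C@H](C[N+](=O)[O-])CC/C=C(\C)CCC=C(C)C)CCC#C | intermediate
15 | sodium nitronate of 14 | COC(=O)C[C@H]([C@H](C=[N+]([O-])[O-])CC/C=C(\C)CCC=C(C)C)CCC#C.[Na+] | intermediate
16 | methyl (3R,4R,7E)-3-(but-3-yn-1-yl)-4-(dimethoxymethyl)-8,12-dimethyltrideca-7,11-dienoate | COC(=O)C[C@H]([C@H](C(OC)OC)CC/C=C(\C)CCC=C(C)C)CCC#C | intermediate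
17 | (3R,4R,7E)-3-(but-3-yn-1-yl)-4-(dimethoxymethyl)-8,12-dimethyltrideca-7,11-dienal | O=CC[C@H]([C@H](C(OC)OC)CC/C=C(\C)CCC=C(C)C)CCC#C | intermediate
18 | (5R,6R,9E)-6-(dimethoxymethyl)-10,14-dimethyl-2-oxo-5-(2-oxoethyl)pentadeca-9,13-dien-1-yl acetate | CC(=O)OCC(=O)CC[C@H](CC=O)[C@H](C(OC)OC)CC/C=C(\C)CCC=C(C)C | intermediate
19 | {(3S)-3-[(2R,5E)-1,1-dimethoxy-6,10-dimethylundeca-5,9-dien-2-yl]-2-formylcyclopent-1-en-1-yl}methyl acetate | CC(=O)OCC1=C(C=O)[C@H]([C@H](C(OC)OC)CC/C=C(\C)CCC=C(C)C)CC1 | intermediate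
20 | {(3S)-2-formyl-3-[(2R,5E)-6,10-dimethyl-1-oxoundeca-5,9-dien-2-yl]cyclopent-1-en-1-yl}methyl acetate | CC(=O)OCC1=C(C=O)[C@H]([C@H](C=O)CC/C=C(\C)CCC=C(C)C)CC1 | target

**Totals**
Total step count: 9. Longest linear sequence: 8 (steps 1, 2, 4, 5, 6, 7, 8, 9).

**Three steps most likely to fail**

Step 4. Risks are the competing acyl-anion (Stetter-type) addition, carbene trapping by the nitroalkene, and a lower anti:syn ratio for an alkyl/alkyl pair than for the aryl cases. The fallback sets out from 5 and 13 and comes back at 20. It joins the same two carbons by enamine/iminium catalysis instead. Aldehyde 5 is homologated by Wittig methoxymethylenation (Ph3P=CHOMe) to the enol ether (5E)-1-methoxy-6,10-dimethylundeca-1,5,9-triene F1, which dilute acid hydrolyses to (5E)-6,10-dimethylundeca-5,9-dienal F2. The alkyne of 13 is oxidised under the step 7 gold conditions to (5E)-2,7-dioxohept-5-en-1-yl acetate F3. With (S)-2-[diphenyl(trimethylsilyloxy)methyl]pyrrolidine and PhCO2H in toluene, the enamine of F2 adds to the iminium ion of F3, and the resulting enamine closes onto the acetoxy ketone and dehydrates. Shielding of the same face in both the enamine and the iminium ion gives the (3S, side-chain R) arrangement, so this cascade delivers 20 directly.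

Step 7. Risks are over-oxidation of the gold carbene, acetal loss in acetic acid, and carbene capture by an alkene. The fallback sets out from 17 and comes back at 18. The alkyne C–H is brominated (N-bromosuccinimide, cat. AgNO3, acetone) to (3R,4R,7E)-3-(4-bromobut-3-yn-1-yl)-4-(dimethoxymethyl)-8,12-dimethyltrideca-7,11-dienal F4. Gold-catalysed hydration of the bromoalkyne (Ph3PAuNTf2, monovalent gold, wet 1,2-dichloroethane) gives the bromomethyl ketone (3R,4R,7E)-3-(4-bromo-3-oxobutyl)-4-(dimethoxymethyl)-8,12-dimethyltrideca-7,11-dienal F5. Displacement of bromide with KOAc in acetone then gives 18.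

Step 5. The risk is protonation or methanol addition at the trisubstituted alkenes in methanolic H2SO4. The fallback sets out from 14 and comes back at 16. The nitronate (NaOMe, MeOH) is reduced with aqueous TiCl3 buffered with NH4OAc (reductive Nef) to the free aldehyde methyl (3R,4R,7E)-3-(but-3-yn-1-yl)-4-formyl-8,12-dimethyltrideca-7,11-dienoate F6. F6 is then acetalised with HC(OMe)3 and pyridinium p-toluenesulfonate in MeOH to give 16.

**Further compounds**
F1 | step 4 | (5E)-1-methoxy-6,10-dimethylundeca-1,5,9-triene (E/Z mixture at the enol ether) | COC=CCC/C=C(\C)CCC=C(C)C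
F2 | step 4 | (5E)-6,10-dimethylundeca-5,9-dienal | O=CCCC/C=C(\C)CCC=C(C)C
F3 | step 4 | (5E)-2,7-dioxohept-5-en-1-yl acetate | CC(=O)OCC(=O)CC/C=C/C=O
F4 | step 7 | (3R,4R,7E)-3-(4-bromobut-3-yn-1-yl)-4-(dimethoxymethyl)-8,12-dimethyltrideca-7,11-dienal | O=CC[C@H]([C@H](C(OC)OC)CC/C=C(\C)CCC=C(C)C)CCC#CBr
F5 | step 7 | (3R,4R,7E)-3-(4-bromo-3-oxobutyl)-4-(dimethoxymethyl)-8,12-dimethyltrideca-7,11-dienal | O=CC[C@H]([C@H](C(OC)OC)CC/C=C(\C)CCC=C(C)C)CCC(=O)CBr
F6 | step 5 | methyl (3R,4R,7E)-3-(but-3-yn-1-yl)-4-formyl-8,12-dimethyltrideca-7,11-dienoate | COC(=O)C[C@H]([C@H](C=O)CC/C=C(\C)CCC=C(C)C)CCC#C
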